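## Retrosynthetic overview

1. The ester bond is made last: palmitoyl chloride acylates the axial C6 lithium alkoxide generated by equatorial hydride delivery to (R)-dehydrololiolide, which sets 6S.
2. Both rings are closed in one step: a Ni(0)-catalysed carbonylative [2+2+1] (hetero-Pauson–Khand) of an acyclic alkynyl methyl ketone with CO forms C3a–C7a (cyclohexane) and C3–C2/C2–O1 (butenolide).
3. 7aR is relayed from a temporary (R)-silyloxy centre at C6, which sits equatorial in the cyclisation and is afterwards oxidised to the ketone.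
4. The alkynyl ketone comes from 2,2-dimethylpent-4-enal by alkyne homologation, ozonolysis, Brown methallylation, silylation and a second ozonolysis.
5. The acyl chain comes from oct-1-ene and 7-bromohept-1-ene (alkyl–alkyl Suzuki), then hydroformylation, oxidation and acid chloride formation.

Assumption: (−)-Ipc2BOMe (from (+)-α-pinene), the Bestmann–Ohira reagent, 9-BBN, L-Selectride, ligands and metal catalysts are purchased reagents; 2-methylallylmagnesium chloride is bought as its THF solution.

## Route

Step 1
Reactants: 1 2,2-dimethylpent-4-enal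
Product: 2 4,4-dimethylhex-1-en-5-yne
Conditions: Bestmann–Ohira reagent (1.3 equiv), K2CO3 (2 equiv), MeOH, 0 °C to rt, 16 h; pentane extraction, careful distillation (volatile, kept as a concentrated solution)
Reagents that add atoms: dimethyl (1-diazo-2-oxopropyl)phosphonate, COP(=O)(OC)C(=[N+]=[N-])C(C)=O
Why: Seyferth–Gilbert homologation (Ohira–Bestmann variant) converts the non-enolisable neopentyl aldehyde into the terminal alkyne under mild basic conditions that leave the allyl group untouched.

Step 2
Reactants: 2 4,4-dimethylhex-1-en-5-yne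
Product: 4 3,3-dimethylpent-4-ynal, via secondary ozonide 3 (not isolated)
Conditions: O3, CH2Cl2, −78 °C (Sudan Red 7B end point); Me2S, −78 °C to rt; used as a concentrated Et2O solution
Reagents that add atoms: ozone, [O-][O+]=O
Why: Criegee ozonolysis cleaves the terminal alkene orders of magnitude faster than the terminal alkyne, so titration to the indicator end point and reductive work-up give the ynal selectively.

Step 3
Reactants: 4 3,3-dimethylpent-4-ynal; 5 2-methylallylmagnesium chloride
Product: 8 (S)-2,6,6-trimethyloct-1-en-7-yn-4-ol, via B-methallyl-Ipc2-borane 6 (not isolated), via Ipc2-borinate ester 7 (not isolated)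
Conditions: (−)-Ipc2BOMe (1.3 equiv), 5 (1.25 equiv), Et2O, −78 °C to rt, 1 h; then 4, −78 °C, 3 h; then 3 M NaOH, 30% H2O2, rt
Reagents that add atoms: none
Why: Brown asymmetric methallylation; the (+)-α-pinene-derived B-methallyl borane adds through a closed Zimmerman–Traxler chair to the Si face of the aldehyde and sets the carbinol centre as S (about 92–96% ee expected).

Step 4
Reactants: 8 (S)-2,6,6-trimethyloct-1-en-7-yn-4-ol
Product: 9 (S)-triethyl[(2,6,6-trimethyloct-1-en-7-yn-4-yl)oxy]silane
Conditions: TESCl (1.2 equiv), imidazole (2 equiv), DMF, 0 °C to rt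
Reagents that add atoms: chlorotriethylsilane, CC[Si](Cl)(CC)CC
Why: Standard imidazole-promoted silylation; the TES ether survives ozonolysis and nickel catalysis and serves as the equatorial control group in step 6.

Step 5
Reactants: 9 (S)-triethyl[(2,6,6-trimethyloct-1-en-7-yn-4-yl)oxy]silane
Product: 11 (R)-6,6-dimethyl-4-[(triethylsilyl)oxy]oct-7-yn-2-one, via methyl trioxolane 10 (not isolated)
Conditions: O3, CH2Cl2, −78 °C (Sudan Red 7B end point); Me2S, −78 °C to rt
Reagents that add atoms: ozone, [O-][O+]=O
Why: Chemoselective ozonolysis of the 1,1-disubstituted alkene in the presence of the alkyne unveils the methyl ketone; the stereocentre is untouched and its descriptor changes from S to R only through CIP priorities.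

Step 6
Reactants: 11 (R)-6,6-dimethyl-4-[(triethylsilyl)oxy]oct-7-yn-2-one
Product: 12 (6R,7aR)-4,4,7a-trimethyl-6-[(triethylsilyl)oxy]-5,6,7,7a-tetrahydro-1-benzofuran-2(4H)-one
Conditions: Ni(cod)2 (10 mol %), PCy3 (20 mol %), HCO2Ph (1.5 equiv, syringe pump over 8 h), Et3N (20 mol %), toluene (0.02 M), 70 °C; chromatographic removal of any C7a epimer
Reagents that add atoms: phenyl formate (CO donor), O=COc1ccccc1
Why: Proposed new method: Ni(0)-catalysed carbonylative [2+2+1] (hetero-Pauson–Khand) annulation of an unactivated alkynyl methyl ketone; Ni(0)/PCy3 binds the tert-alkyl alkyne and the ketone and undergoes oxidative cyclisation (C3a–C7a bond, six-membered ring closed through a chair with OTES equatorial and the ketone methyl axial because the oxygen must lie in the plane of the oxanickelacyclopentene, hence 7aR with O1 cis to the C6 oxygen), CO released slowly from phenyl formate/Et3N (low stationary CO avoids Ni(CO)n sinks) inserts into the Ni–C(sp2) bond, and acyl–alkoxide C–O reductive elimination closes the butenolide and returns Ni(0); closest known reaction types are the Ru3(CO)12-catalysed cyclocarbonylation of yne-aldehydes, the Ni(0)-catalysed [2+2+1] of imines, alkynes and phenyl formate to γ-lactams, and Ni-catalysed reductive cyclisation of alkynones through the same oxanickelacycle.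

Step 7
Reactants: 12 (6R,7aR)-4,4,7a-trimethyl-6-[(triethylsilyl)oxy]-5,6,7,7a-tetrahydro-1-benzofuran-2(4H)-one
Product: 14 (R)-4,4,7a-trimethyl-7,7a-dihydro-1-benzofuran-2,6(4H,5H)-dione ((R)-dehydrololiolide), via free C6 alcohol 13 (not isolated)
Conditions: Jones reagent (CrO3, H2SO4, H2O; 3 equiv), acetone, 0 °C to rt, 2 h
Reagents that add atoms: none
Why: Jones oxidation: the aqueous acid cleaves the labile TES ether and Cr(VI) oxidises the liberated secondary alcohol in the same pot; the C6 relay centre is removed and the quaternary C7a centre is not affected.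

Step 8
Reactants: 15 oct-1-ene; 16 7-bromohept-1-ene
Product: 18 pentadec-1-ene, via B-octyl-9-BBN 17 (not isolated)
Conditions: 15 (1.05 equiv), 9-BBN (1.0 equiv B–H), THF, rt, 3 h; then 16 (1.0 equiv), Pd(OAc)2 (4 mol %), PCy3 (8 mol %), K3PO4·H2O (1.2 equiv), THF, rt, 20 h
Reagents that add atoms: none
Why: Anti-Markovnikov hydroboration followed by alkyl–alkyl Suzuki–Miyaura coupling; the bulky electron-rich PCy3 makes oxidative addition of the primary bromide and transmetalation outrun β-hydride elimination, and the remote alkene of 16 is inert once all B–H is consumed.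

Step 9
Reactants: 18 pentadec-1-ene
Product: 19 hexadecanal
Conditions: Rh(acac)(CO)2 (0.5 mol %), BIPHEPHOS (2 mol %), CO/H2 (1:1, 10 bar), toluene, 80 °C
Reagents that add atoms: carbon monoxide, [C-]#[O+]
Why: Rh/bisphosphite hydroformylation gives the linear aldehyde from an unfunctionalised 1-alkene with very high linear:branched selectivity.

Step 10
Reactants: 19 hexadecanal
Product: 20 hexadecanoic acid (palmitic acid)
Conditions: NaClO2, NaH2PO4, 2-methylbut-2-ene, t-BuOH/H2O, rt
Reagents that add atoms: sodium chlorite, [Na+].[O-]Cl=O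
Why: Pinnick oxidation converts the aldehyde cleanly into the acid while the alkene scavenger traps HOCl.

Step 11
Reactants: 20 hexadecanoic acid
Product: 21 hexadecanoyl chloride
Conditions: (COCl)2 (1.5 equiv), DMF (cat.), CH2Cl2, 0 °C to rt; evaporate
Reagents that add atoms: oxalyl chloride, O=C(Cl)C(Cl)=O
Why: Vilsmeier-catalysed acid chloride formation gives the acyl donor with only gaseous by-products.

Step 12
Reactants: 14 (R)-dehydrololiolide; 21 hexadecanoyl chloride
Product: 23 (−)-3-O-palmitoylloliolide, (6S,7aR)-4,4,7a-trimethyl-2-oxo-2,4,5,6,7,7a-hexahydro-1-benzofuran-6-yl hexadecanoate, via lithium C6 alkoxide 22 (not isolated)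
Conditions: L-Selectride (1.05 equiv), THF, −78 °C, 1 h; then 21 (1.5 equiv), DMAP (0.2 equiv), −78 °C to rt; pH 7 buffer/H2O2 work-up
Reagents that add atoms: none
Why: Sterically controlled ketone reduction: the bulky hydride attacks from the equatorial face, away from the two syn-axial methyl groups at C4 and C7a (as in 3,3,5-trimethylcyclohexanone), giving the axial 6S alkoxide, which is O-acylated in situ with retention.

## Compound list

1 | 2,2-dimethylpent-4-enal | O=CC(C)(C)CC=C | starting material
2 | 4,4-dimethylhex-1-en-5-yne | C=CCC(C)(C)C#C | intermediate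
3 | 3-(2,2-dimethylbut-3-yn-1-yl)-1,2,4-trioxolane (racemic secondary ozonide) | C#CC(C)(C)CC1OCOO1 | intermediate
4 | 3,3-dimethylpent-4-ynal | O=CCC(C)(C)C#C | intermediate
5 | 2-methylallylmagnesium chloride | C=C(C)C[Mg]Cl | starting material
6 | B-(2-methylallyl)bis[(1R,2S,3R,5R)-isopinocampheyl]borane | C=C(C)CB([C@@H]1C[C@@H]2C[C@H]([C@H]1C)C2(C)C)[C@@H]1C[C@@H]2C[C@H]([C@H]1C)C2(C)C | intermediate
7 | bis[(1R,2S,3R,5R)-isopinocampheyl]borinic acid (S)-2,6,6-trimethyloct-1-en-7-yn-4-yl ester | C=C(C)C[C@H](OB([C@@H]1C[C@@H]2C[C@H]([C@H]1C)C2(C)C)[C@@H]1C[C@@H]2C[C@H]([C@H]1C)C2(C)C)CC(C)(C)C#C | intermediate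
8 | (S)-2,6,6-trimethyloct-1-en-7-yn-4-ol | C=C(C)C[C@H](O)CC(C)(C)C#C | intermediate
9 | (S)-triethyl[(2,6,6-trimethyloct-1-en-7-yn-4-yl)oxy]silane | C=C(C)C[C@H](O[Si](CC)(CC)CC)CC(C)(C)C#C | intermediate
10 | triethyl{[(2R)-4,4-dimethyl-1-(3-methyl-1,2,4-trioxolan-3-yl)hex-5-yn-2-yl]oxy}silane (epimers at the trioxolane carbon) | CC1(C[C@H](O[Si](CC)(CC)CC)CC(C)(C)C#C)OCOO1 | intermediate
11 | (R)-6,6-dimethyl-4-[(triethylsilyl)oxy]oct-7-yn-2-one | CC(=O)C[C@H](O[Si](CC)(CC)CC)CC(C)(C)C#C | intermediate
12 | (6R,7aR)-4,4,7a-trimethyl-6-[(triethylsilyl)oxy]-5,6,7,7a-tetrahydro-1-benzofuran-2(4H)-one | CC[Si](CC)(CC)O[C@@H]1CC(C)(C)C2=CC(=O)O[C@]2(C)C1 | intermediate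
13 | (6R,7aR)-6-hydroxy-4,4,7a-trimethyl-5,6,7,7a-tetrahydro-1-benzofuran-2(4H)-one (6-epi-loliolide) | O[C@@H]1CC(C)(C)C2=CC(=O)O[C@]2(C)C1 | intermediate
14 | (R)-4,4,7a-trimethyl-7,7a-dihydro-1-benzofuran-2,6(4H,5H)-dione ((R)-dehydrololiolide) | O=C1CC(C)(C)C2=CC(=O)O[C@]2(C)C1 | intermediate
15 | oct-1-ene | C=CCCCCCC | starting material
16 | 7-bromohept-1-ene | C=CCCCCCBr | starting material
17 | 9-octyl-9-borabicyclo[3.3.1]nonane | CCCCCCCCB1C2CCCC1CCC2 | intermediate
18 | pentadec-1-ene | C=CCCCCCCCCCCCCC | intermediate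
19 | hexadecanal | CCCCCCCCCCCCCCCC=O | intermediate
20 | hexadecanoic acid | CCCCCCCCCCCCCCCC(=O)O | intermediate
21 | hexadecanoyl chloride | CCCCCCCCCCCCCCCC(=O)Cl | intermediate
22 | lithium (6S,7aR)-4,4,7a-trimethyl-2-oxo-2,4,5,6,7,7a-hexahydro-1-benzofuran-6-olate | [Li+].[O-][C@H]1CC(C)(C)C2=CC(=O)O[C@]2(C)C1 | intermediate
23 | (−)-3-O-palmitoylloliolide | CCCCCCCCCCCCCCCC(=O)O[C@H]1CC(C)(C)C2=CC(=O)O[C@]2(C)C1 | target

## Step count and risks

Total steps: 12. Longest linear sequence: 8 (steps 1–7 and 12). The acyl branch (steps 8–11) joins in step 12.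

**Step 6 (proposed new hetero-Pauson–Khand).** Risks are slow oxidative cyclisation of the ketone, Ni–carbonyl deactivation and alkyne oligomerisation. Any C7a epimer must be removed at 12, because after step 7 it would become the enantiomer of 14. Fallback with known chemistry, setting out from 9 and returning at 12: deprotonate the alkyne of 9 with n-BuLi (THF, −78 °C) and quench with methyl chloroformate to give methyl (6S)-4,4,8-trimethyl-6-[(triethylsilyl)oxy]non-8-en-2-ynoate F1. Ozonolysis (O3, CH2Cl2, −78 °C; Me2S) gives methyl (6R)-4,4-dimethyl-8-oxo-6-[(triethylsilyl)oxy]non-2-ynoate F2. SmI2 (2.5 equiv, THF/HMPA, t-BuOH, −78 to 0 °C) then effects a ketyl–alkynoate 6-exo-dig reductive cyclisation through the same chair (OTES equatorial), and the samarium alkoxide lactonises onto the Z-ester to give 12.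

**Step 12 (one-pot reduction and acylation).** Risks are incomplete facial selectivity and sluggish acylation of the hindered axial alkoxide in the presence of the borane. Fallback, setting out from 14 and returning at 23: reduce 14 with L-Selectride (THF, −78 °C), work up and isolate (−)-loliolide F3, confirming the axial alcohol by its narrow H-6 multiplet. Then acylate the purified alcohol with 21, pyridine and DMAP (CH2Cl2, 40 °C) to reach 23.

**Step 8 (alkyl–alkyl Suzuki).** Risks are β-hydride elimination and oxygen sensitivity of the Pd/PCy3 system. Fallback, setting out from 15 and 16 and returning at 18: radical anti-Markovnikov hydrobromination of 15 (HBr, dibenzoyl peroxide, hexane) gives 1-bromooctane F4. Magnesium in THF converts it into octylmagnesium bromide F5. Li2CuCl4 (3 mol %)-catalysed Kumada–Kochi coupling with 16 (THF/NMP, 0 °C) gives 18.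

## Further compounds

F1 | step 6 | methyl (6S)-4,4,8-trimethyl-6-[(triethylsilyl)oxy]non-8-en-2-ynoate | C=C(C)C[C@H](O[Si](CC)(CC)CC)CC(C)(C)C#CC(=O)OC
F2 | step 6 | methyl (6R)-4,4-dimethyl-8-oxo-6-[(triethylsilyl)oxy]non-2-ynoate | CC(=O)C[C@H](O[Si](CC)(CC)CC)CC(C)(C)C#CC(=O)OC
F3 | step 12 | (−)-loliolide, (6S,7aR)-6-hydroxy-4,4,7a-trimethyl-5,6,7,7a-tetrahydro-1-benzofuran-2(4H)-one | O[C@H]1CC(C)(C)C2=CC(=O)O[C@]2(C)C1
F4 | step 8 | 1-bromooctane | CCCCCCCCBr
F5 | step 8 | octylmagnesium bromide | CCCCCCCC[Mg]Br
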